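- I kept the charge small, 10 mM of starting material against 9.00 mM of coupling partner, and I left these flasks for you with these questions:

| flask | starting material | coupling partner | temperature | time | remark |
|---|---|---|---|---|---|
| epsilon | 10 mM | 9.00 mM (fed, over 5.0 h) | 50 °C | 25 h | all else is in the flask from the start; the feed brings no volume worth counting |
| delta | 10 mM | 9.00 mM (fed, over 20 h) | 50 °C | 25 h | all else is in the flask from the start; the feed brings no volume worth counting |
| eta | 10 mM | 9.00 mM (fed, over 20 h) |  | 25 h | the addition at 10 °C, then warmed to 50 °C; the feed brings no volume worth counting |
| theta | 10 mM (fed, over 20 h) | 9.00 mM | 50 °C | 25 h | all else is in the flask from the start; the feed brings no volume worth counting |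
| zeta | 10 mM | 9.00 mM | 50 °C | 25 h | everything together at the start |

* the flask with the highest share of target in target plus side product ("all alike" if they lie within 1.5 percentage points) (epsilon / delta / eta / theta / zeta / all alike)
* share of target in target plus side product at the end, epsilon
* share of target in target plus side product at the end, delta
* share of target in target plus side product at the end, eta
* share of target in target plus side product at the end, theta
* share of target in target plus side product at the end, zeta

- what is said of target includes crystals
- crystals is a solid; its amount is given per volume of the solution
- all constants are for 50 °C and move with temperature by the activation energies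

    starting material + coupling partner → intermediate (k1 = 4.5 L mol⁻¹ h⁻¹, Ea1 = 56.0 kJ mol⁻¹)
    intermediate → target (k2 = 0.11 h⁻¹, Ea2 = 105 kJ mol⁻¹)
    intermediate → side product (k3 = 0.029 h⁻¹, Ea3 = 98.0 kJ mol⁻¹)
    crystals ⇌ target, rate k4*(cs4 - [target]) while solid is left; crystals form when [target] > cs4 (cs4 = 4.4 mM, k4 = 0.20 h⁻¹)
    intermediate → decomposed reagent (k5 = 0.027 h⁻¹, Ea5 = 97.0 kJ mol⁻¹)
    (constants at 50 °C)

- The intermediate goes to target and to side product by first-order steps, so c(intermediate) cancels from the ratio of their rates. 0.11 h⁻¹ over its sum with 0.029 h⁻¹ gave 79.1% at 50 °C. This is the branch share (the selectivity of the branch), the part of what leaves the intermediate for target or side product that becomes target.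
- When you arrived at 25 h, I expected an unfinished flask, because in zeta the half-life of starting material by its first step alone, at the charged concentrations, is 17 h, about 1.47 half-lives in that time. The branch share holds no conversion, so I saw no reason to wait for more.
- Eta was the flask to count, because its activation energies favour the side product in the cold. But at 10 °C the two branches together made 0.0122 turnovers in 20 h, hardly any, so I expected eta's products to form after warming.
- Please leave the feeds and the crystals alone: the branch share holds no feed time, crystals count as target, and the loss to decomposed reagent does not shift the share. I committed to 79.1% for each flask.
- The forecast agreed, with 79.1%, 79.1%, 79.1%, 79.1% and 79.1% in the order asked, and all alike as the choice, holding the share to stand “whatever the feed mode or the conversion”.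
- The simulation gave 79.1%, 79.1%, 79.1%, 79.1% and 79.1% in that order, and all alike.
- Eta stood at 79.1% with 82% of its starting material still unreacted. I applied the branch share to the neighbouring eta flask with 23 mM of coupling partner. Its target and side product together came to 12.7% of the starting material charged, so 79.1% of that gave 10.1% of the starting material charged as target. That flask gave 79.1% as its share, with 25.1% of the starting material standing as intermediate at 25.0 h.

All constants belong to no real substance; no experiment stands behind them.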